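The retrosynthesis cuts C2–Br and C3–Br first (C3–Br goes back to a C3 carboxyl group), then the C3–C3a bond of the pyrrole ring, then N1–C2, and last an auxiliary C–I bond on the benzene ring.
In the forward direction, the benzene ring arrives with both bromines in 3,4-dibromoaniline 1. Iodination gives 2, addition of its nitrogen to methyl propiolate 3 joins N1–C2 (enamino ester 4), and palladium closes the only new ring, the pyrrole, at C3–C3a (5, then 6).
The enabling feature is that C3a is the benzene carbon ortho to N1, so an iodine there marks the site of closure. C3 is the nucleophilic end of the N1–C2=C3 enamine, kept stable by its ester, and C5–Br and C6–Br are spectators on the benzene ring.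
In the endgame, the C3 ester is saponified (7) and exchanged for bromine by ipso-bromodecarboxylation (8), and C2 is brominated in the same flask to give 9.
The target is planar and has no stereocentre. The only stereo-element on the way, the Z double bond of 4, is set by an internal hydrogen bond and disappears on aromatisation.

Key step: step 3

Remark: 4 is drawn as its Z isomer. Any E isomer formed alongside can be carried on, since both should converge on 6 through enamine–imine equilibration. Indole numbering is used for all ring atoms from 5 onward.

Step 1
Reactants: 1 3,4-dibromoaniline
Product: 2 4,5-dibromo-2-iodoaniline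
Conditions: NIS (1.0 equiv), AcOH, rt, dark
Reagents that add atoms: N-iodosuccinimide (NIS), O=C1CCC(=O)N1I
Why: Electrophilic aromatic iodination is directed by the amino group to its ortho and para positions, and since para carries bromine and one ortho site is squeezed between NH2 and Br, iodine should enter at the open ortho carbon C6 of 1, which becomes C2 of 2.

Step 2
Reactants: 2 4,5-dibromo-2-iodoaniline; 3 methyl propiolate
Product: 4 methyl (Z)-3-[(4,5-dibromo-2-iodophenyl)amino]prop-2-enoate
Conditions: 3 (2 equiv), MeOH, 65 °C, sealed tube, 48 h
Reagents that add atoms: none
Why: Aza-Michael (conjugate) addition of the aniline nitrogen to the activated alkyne, with methanol as proton shuttle, should give the push–pull enamino ester, whose Z geometry is the thermodynamic one because of the six-membered N–H···O=C hydrogen bond.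

Step 3
Reactants: 4 methyl (Z)-3-[(4,5-dibromo-2-iodophenyl)amino]prop-2-enoate
Product: 6 methyl 5,6-dibromo-1H-indole-3-carboxylate, via methyl 5,6-dibromo-3H-indole-3-carboxylate 5 (not isolated)
Conditions: Pd(OAc)2 (5 mol %), n-Bu4NCl (1 equiv), NaHCO3 (2.5 equiv), DMF, 80 °C, Ar
Reagents that add atoms: none
Why: In-situ reduction of Pd(OAc)2 supplies zerovalent palladium, oxidative addition occurs at the carbon–iodine bond of 4, and the nucleophilic enamine carbon that bears the ester (the future C3) then binds to the divalent arylpalladium centre while hydrogencarbonate removes the N–H proton, so that a six-membered azapalladacycle forms with net loss of HI. Reductive elimination from this palladacycle makes the C3–C3a bond and releases the catalyst together with the 3H-indole 5, whose 1,3-proton shift to the aromatic 1H-indole 6 drives the sequence forward. The closest known reaction type is the palladium-catalysed intramolecular Heck-type cyclisation of N-(2-haloaryl) enaminones and enamino esters to 3-acylindoles and indole-3-carboxylates. The single ring closure is formally 5-endo-trig, a mode that is awkward for a concerted syn carbopalladation but unproblematic by the palladacycle and reductive-elimination path. No stereocentre is carried out of the step, because C3 of 5 arises without control and is flattened by the tautomerisation, and the double-bond geometry of 4 does not matter since Z and E forms equilibrate through the imine tautomer. The selectivity needed is insertion at C–I in the presence of two C–Br bonds, secured by the weaker C–I bond and by phosphine-free, chloride-assisted conditions at moderate temperature under which aryl bromides should stay untouched, while the regiochemistry (5,6- and not 4,5-dibromo) is locked by the site of the iodine in 4.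

Step 4
Reactants: 6 methyl 5,6-dibromo-1H-indole-3-carboxylate
Product: 7 5,6-dibromo-1H-indole-3-carboxylic acid
Conditions: NaOH (5 equiv), MeOH–THF–H2O, 65 °C; then 1 M HCl, 0 °C, pH 3
Reagents that add atoms: sodium hydroxide, [Na+].[OH-]
Why: Saponification (BAc2) of this vinylogous carbamate ester is slow but should be clean with excess hydroxide at reflux, the aryl bromides have no activation for nucleophilic aromatic substitution, and acidification in the cold avoids premature acid-catalysed loss of CO2.

Step 5
Reactants: 7 5,6-dibromo-1H-indole-3-carboxylic acid
Product: 9 2,3,5,6-tetrabromo-1H-indole, via 3,5,6-tribromo-1H-indole 8 (not isolated)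
Conditions: NBS (1.05 equiv), dry DMF, 0 °C to rt; then NBS (1.05 equiv), 0 °C to rt, dark; aq Na2S2O3/NaHCO3 work-up
Reagents that add atoms: N-bromosuccinimide (NBS), O=C1CCC(=O)N1Br
Why: This is a halodecarboxylation of an electron-rich heteroaromatic acid (ionic Hunsdiecker-type ipso-substitution) in which electrophilic bromine attacks the enamine-like C3, the σ-complex expels CO2 and a proton to give 8, and the second equivalent brominates C2, the only open pyrrole position, by ordinary electrophilic substitution while the benzene ring stays deactivated by its two bromines.

Compound list
1 | 3,4-dibromoaniline | Nc1ccc(Br)c(Br)c1 | starting material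
2 | 4,5-dibromo-2-iodoaniline | Nc1cc(Br)c(Br)cc1I | intermediate
3 | methyl propiolate | COC(=O)C#C | starting material
4 | methyl (Z)-3-[(4,5-dibromo-2-iodophenyl)amino]prop-2-enoate | COC(=O)/C=C\Nc1cc(Br)c(Br)cc1I | intermediate
5 | methyl 5,6-dibromo-3H-indole-3-carboxylate (racemic, transient, not isolated) | COC(=O)C1C=Nc2cc(Br)c(Br)cc12 | intermediate
6 | methyl 5,6-dibromo-1H-indole-3-carboxylate | COC(=O)c1c[nH]c2cc(Br)c(Br)cc12 | intermediate
7 | 5,6-dibromo-1H-indole-3-carboxylic acid | OC(=O)c1c[nH]c2cc(Br)c(Br)cc12 | intermediate
8 | 3,5,6-tribromo-1H-indole (not isolated) | Brc1c[nH]c2cc(Br)c(Br)cc12 | intermediate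
9 | 2,3,5,6-tetrabromo-1H-indole | Brc1cc2[nH]c(Br)c(Br)c2cc1Br | target

Total step count: 5
Longest linear sequence: 5 steps (1 to 9)

Steps most likely to fail

**Step 5.** On this electron-poor indole, ipso attack at C3 and the loss of CO2 may lag behind oxidation of the pyrrole ring by NBS and traces of water. The acid-sensitive product may also degrade during a prolonged reaction. The fallback separates C–C cleavage from C–Br formation.
- It sets out from 7. Acid-catalysed protodecarboxylation (2 M HCl–dioxane, 90 °C; protonation at C3, then loss of CO2) should give 5,6-dibromo-1H-indole F1.
- One equivalent of NBS in DMF at 0 °C then brominates the free C3.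
- The route is rejoined at 8, which takes up the second equivalent as before to give 9.

**Step 3.** Halogen selectivity may erode through insertion of palladium into a C–Br bond of substrate or product, followed by oligomerisation or hydrodehalogenation. Protodeiodination and hydrolytic cleavage of the enamine at 80 °C are further risks. The fallback closes the pyrrole ring at N1–C2 instead of C3–C3a.
- It sets out from 2. Sonogashira coupling with trimethylsilylacetylene (PdCl2(PPh3)2, CuI, Et3N, THF, rt, a temperature at which only the C–I bond should react) should give 4,5-dibromo-2-[(trimethylsilyl)ethynyl]aniline F2.
- K2CO3 in MeOH removes the silyl group to give 4,5-dibromo-2-ethynylaniline F3.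
- Metal-free 5-endo-dig hydroamination with KOt-Bu in NMP at rt should give 5,6-dibromo-1H-indole F1.
- Bromination of F1 with one equivalent of NBS comes back to the route at 8.

**Step 2.** The nitrogen of the trihalogenated, ortho-hindered aniline is a weak nucleophile. The addition may therefore be too slow to compete with oligomerisation of the alkyne or with a second N-vinylation. The fallback activates the electrophile instead of relying on the amine.
- It sets out from 2. Acid-catalysed condensation with commercial methyl 3,3-dimethoxypropanoate (cat. p-TsOH, toluene, 110 °C, methanol distilled off) passes through an oxocarbenium ion that even a weakly basic aniline should capture.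
- Loss of the second methanol delivers the same hydrogen-bonded Z enamino ester, so the route is rejoined at 4 without any new isolated compound.

Further compounds
F1 | step 5 | 5,6-dibromo-1H-indole | Brc1cc2cc[nH]c2cc1Br
F2 | step 3 | 4,5-dibromo-2-[(trimethylsilyl)ethynyl]aniline | C[Si](C)(C)C#Cc1cc(Br)c(Br)cc1N
F3 | step 3 | 4,5-dibromo-2-ethynylaniline | C#Cc1cc(Br)c(Br)cc1N
F0 | step 2 | none | none
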